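Assumption (remark on the chemistry): the (R) antipode of Cl,MeO-BIPHEP is taken to deliver the allyl group to the Re face of the transient aldehyde 5 and so to give (S)-6; this sense is to be confirmed on 6 by Mosher ester analysis, and the ligand antipode exchanged if it proves opposite.

## Structural features

The target 13 is an open-chain 1,7-diarylheptane-3,5-diol: a seven-carbon chain joins ring A (4-hydroxy-3-methoxyphenyl, on C1) to ring B (4-hydroxy-3,5-dimethoxyphenyl, on C7), and the two arenes are the only rings. The only stereocentres are C3 and C5, both S, separated by the C4 methylene and standing in a 1,3-anti relationship. The chain is almost C2-symmetric; only the extra methoxy group on ring B distinguishes the ends, so any plan built on a symmetric core has to tell two nearly identical ends apart. The fragile parts are the two free, electron-rich phenols (oxidation, quinone methide formation, O-alkylation) and the arenes themselves, which are good nucleophiles toward cations; the diol itself is configurationally robust. The real difficulty is to set the remote anti diol in one absolute sense with few asymmetric operations while placing the correct aryl group at each end. The key step uses the fact that the oxygen on C5 and the benzylic carbon C1 can be tied into a tetrahydropyran made of O, C1, C2, C3, C4 and C5; in its all-equatorial chair the C3 oxygen and the C5 side chain are cis, and this is exactly the anti diol once the ring is opened. The para-hydroxyl of ring A then makes the ring C1–O bond a labile benzylic ether, so that hydrogen on palladium can remove the ring and the temporary C1 stereocentre.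

## Logic of the disconnections

13 to 11 (through 12). The first backward move is a reconnection: C1 is joined to the oxygen on C5 and the phenol of ring B is capped as a benzyl ether. The open-chain anti relationship thereby becomes a cis relationship between two equatorial groups on a chair, and C1 becomes a stereocentre that costs nothing because it is erased again. The gain is that the C3 problem is reduced to ring diastereoselectivity. The forward step must cleave the ring C1–O bond, which is benzylic and activated by the para-hydroxyl of ring A, while the non-benzylic C3–O and C5–O bonds and both arenes stay untouched.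

11 to 10. The O–H bonds at C3 and on ring A are exchanged for a trifluoroacetate and an acetate. The C3 oxygen arrives as the ester of the acid that drives the cyclisation, and ring A has to be electron-poor while cations are present. No separate protecting-group step is needed, since both esters fall in one methanolysis. The forward step must be mild enough to leave the benzylic ring ether and the benzyl ether alone.

10 to 6 and 7. Three bonds are cut at once: O–C1, C1–C2 and C3–O. This splits the skeleton into 6 (ring B, C2 to C7, the C5 stereocentre) and 7 (ring A with C1, a purchased aldehyde). One step then builds the ring, one C–C bond and two stereocentres, and only C5 has to come from asymmetric synthesis. The forward step needs a chair transition state with both large groups equatorial, equatorial capture at C3, no 2-oxonia-Cope scrambling and no attack of ring B on the cations. The stereodescriptors of 6 and 10 were recomputed from their structures and agree with 13, and the skeletons need no change. The protecting groups were re-examined and kept. The acetate on 7 is a poor para donor and leaves together with the trifluoroacetate. The benzyl ether on ring B of 6 is the one group that survives the basic steps before the cyclisation and needs no step of its own to come off; its exposure to acid is limited by temperature and time.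

6 to 3 and 4. The C4–C5 bond is cut, which removes the only stereocentre of 6 and leaves an achiral primary alcohol and a C3 allyl donor. The forward step must allylate enantioselectively from the alcohol oxidation level, so that no separate oxidation and no stoichiometric allyl-metal reagent are needed.

3 to 2 to 1. The C5–O bond of 3 is traced back to the terminal alkene of 2 (anti-Markovnikov hydration), and the benzyl ether of 2 to the free phenol 1. This leads to a cheap allylphenol. The hydroboration must be regioselective, and the phenol must be capped first because a free phenol would be O-allylated in the iridium step.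

## Other disconnections considered

Alternative 1: The cut is at C2–C3 and C5–C6, which reduces the diol core to propane-1,3-diol (A1). In the forward sense A1 would be dehydrogenated in the flask at each end and allylated twice by 4 on a chiral iridium catalyst to give (4S,6S)-nona-1,8-diene-4,6-diol (A2), whose carbinol centres have the spatial arrangement of C3 and C5 of 13.
- In favour: both stereocentres are set by the catalyst in one operation, and a double enantioselective reaction of this kind should give the anti isomer in very high enantiomeric purity, because the minor sense is diverted into the meso diastereomer. On absolute and relative stereocontrol this plan is the equal of the chosen one or better, since it needs no relay. It also avoids cation chemistry next to electron-rich arenes.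
- Against: A2 has nine chain carbons, so each allyl group supplies C2 and C1 (or C6 and C7) plus one surplus methylene. The alkenes would have to be cleaved after diol protection and the aryl groups added as aryl-metal reagents at C1 and C7, which leaves benzylic oxygen to be removed again. The two ends of A2 are homotopic, whereas 13 carries ring A at one end and ring B at the other, so the ends can be told apart only statistically or by extra mono-functionalisation.
- Comparison: mechanistically sound and structurally well suited to a symmetric diarylheptanoid, but for this unsymmetrical one it should need roughly eight to nine steps with a statistical step, against six.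

Alternative 2: The cut is at the C3–O and C5–O bonds, traced back to C1–O and C7–O bonds of (1R,2E,5E,7R)-1-[3-methoxy-4-(pivaloyloxy)phenyl]-7-[3,5-dimethoxy-4-(pivaloyloxy)phenyl]hepta-2,5-diene-1,7-diyl diacetate (A3). In the forward step PdCl2(MeCN)2 (divalent palladium) activates each alkene, the acetate carbonyl oxygen adds at C3 (or C5) to form a six-membered acetoxonium intermediate, and its collapse moves each acetate 1,3 across one face of the allyl unit. The product is the (1E,3R,5R,6E)-hepta-1,6-diene-3,5-diyl diacetate (A4), with both alkenes now conjugated to the arenes.
- In favour: conjugation gives a thermodynamic drive, and the suprafacial shift should map (1R,7R) onto (3R,5R), which is the spatial arrangement of 13. Unsymmetrical ends pose no problem, which makes it the equal of the chosen plan on that point. The end game (alkene hydrogenation, ester cleavage) has no ring C–O bond to break, which is a point in its favour over the chosen plan.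
- Against: two benzylic stereocentres have to be made first by two enantioselective events and are then erased, so more asymmetric operations are spent than in the chosen plan. Acetates that are both benzylic and allylic on oxygenated arenes ionise easily, and an ion-pair pathway would transfer chirality incompletely. Fidelity also depends on the E geometry of both alkenes in a skipped diene whose doubly allylic C4 methylene tends to move into conjugation. The cinnamyl-type acetates of A4 are open to C–O hydrogenolysis during the final hydrogenation.
- Comparison: the rearrangement is known chemistry of the same standing as the Prins step, but making A3 in geometrically and enantiomerically pure form should bring the total to about nine or ten steps.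

Alternative 3: The cut is at C1–C2 and C6–C7. The core is (2R,4R)-1,2:4,5-diepoxypentane (A5), which already holds both carbinol centres; the aryl carbons come from 2-[4-(benzyloxy)-3-methoxyphenyl]-1,3-dithiane (A6) and 2-[4-(benzyloxy)-3,5-dimethoxyphenyl]-1,3-dithiane (A7). Lithiated A6 would open one terminal epoxide carbon by SN2 and lithiated A7 the other, giving the bis-dithiane diol (A8); Raney Ni would then reduce both dithianes to methylene groups and the benzyl ethers would be removed. By the CIP rules A8 is (2R,4R) on its pentane-2,4-diol core, because each dithiane-bearing methylene outranks the central one; its arrangement in space is nevertheless that of the (3S,5S) centres of 13.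
- In favour: no stereocentre is made or relayed in the key step, so on stereochemical certainty it is better than the chosen plan. Both C–C bonds come from dependable epoxide openings, and the plan is convergent with a longest linear sequence about equal to that of the chosen route.
- Against: the two epoxides are homotopic, so the first opening has to be stopped at mono-addition by stoichiometry alone. The alkoxide of the mono-adduct can close onto the remaining epoxide. 2-Aryl-2-lithiodithianes are hindered nucleophiles. A5 is a volatile bis-alkylating agent that needs several steps in enantiopure form, and the desulfurisation uses a large excess of Raney Ni.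
- Comparison: about ten steps in total against six, with poorer atom economy, and the chosen plan differentiates the chain ends by construction.

Key step: step 4

## Route

Step 1
Reactants: 1 4-allyl-2,6-dimethoxyphenol
Product: 2 2-(benzyloxy)-1,3-dimethoxy-5-(prop-2-en-1-yl)benzene
Conditions: BnBr (1.2 equiv), K2CO3 (2 equiv), DMF, rt to 50 °C
Reagents that add atoms: benzyl bromide, BrCc1ccccc1
Why: Williamson ether synthesis on the phenoxide; the benzyl ether keeps the phenol from O-allylation in step 3 and from oxidation, withstands the basic steps 2, 3 and 5, and is removed in step 6 without a step of its own.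

Step 2
Reactants: 2 2-(benzyloxy)-1,3-dimethoxy-5-(prop-2-en-1-yl)benzene
Product: 3 3-[4-(benzyloxy)-3,5-dimethoxyphenyl]propan-1-ol
Conditions: 9-BBN (1.3 equiv), THF, 0 °C to rt; then NaOH (3 M aq), H2O2 (30% aq), 0 °C to rt
Reagents that add atoms: hydrogen peroxide, OO
Why: Hydroboration–oxidation; the bulky borane adds boron to the terminal carbon of the monosubstituted alkene, and oxidation with retention gives the primary alcohol, with the aryl benzyl ether inert to both stages.

Step 3
Reactants: 3 3-[4-(benzyloxy)-3,5-dimethoxyphenyl]propan-1-ol; 4 allyl acetate
Product: 6 (3S)-1-[4-(benzyloxy)-3,5-dimethoxyphenyl]hex-5-en-3-ol, via 3-arylpropanal 5 (not isolated)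
Conditions: [Ir(cod)Cl]2 (2.5 mol%), (R)-Cl,MeO-BIPHEP (5 mol%), 4-chloro-3-nitrobenzoic acid (10 mol%), Cs2CO3 (20 mol%), 4 (3 equiv), THF, 100 °C, sealed tube
Reagents that add atoms: none
Why: Krische carbonyl allylation from the alcohol oxidation level (transfer-hydrogenative C–C coupling): the cyclometallated π-allyl iridium benzoate formed in the flask dehydrogenates 3 to aldehyde 5 and adds the allyl group to it through a closed chair-like transition state. The chiral bisphosphine selects the aldehyde face and so sets C5 (S for Re-face delivery), and unbranched 3-arylpropanols are standard substrates for this reaction.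

Step 4
Reactants: 6 (3S)-1-[4-(benzyloxy)-3,5-dimethoxyphenyl]hex-5-en-3-ol; 7 vanillin acetate (4-formyl-2-methoxyphenyl acetate)
Product: 10 (2S,4R,6S)-2-(4-acetoxy-3-methoxyphenyl)-6-{2-[4-(benzyloxy)-3,5-dimethoxyphenyl]ethyl}oxan-4-yl trifluoroacetate, via oxocarbenium ion 8 (not isolated), via tetrahydropyranyl cation 9 (not isolated)
Conditions: 7 (1.3 equiv), CF3CO2H (15 equiv), CH2Cl2, 0 °C to rt; NaHCO3 aq work-up
Reagents that add atoms: trifluoroacetic acid, OC(=O)C(F)(F)F
Why: This is a Prins cyclisation (oxocarbenium–alkene cation–olefin cyclisation), the known route from homoallylic alcohols and aldehydes to all-cis 2,6-disubstituted 4-acyloxytetrahydropyrans. Acid-promoted condensation of 6 with 7 and loss of water gives the (E)-oxocarbenium ion 8, which forms the O–C1 bond. The terminal alkene carbon C2 then attacks C1 in a 6-endo-trig closure of the ring O, C1, C2, C3, C4, C5 through a chair transition state, forming C1–C2 and leaving the charge at C3 in cation 9. The existing C5 centre places its arylethyl chain equatorial and the (E) geometry of 8 places ring A equatorial, so the substrate sets C1 cis to C5. Trifluoroacetate, present in large excess, captures 9 from the equatorial direction, the trajectory that keeps the developing bond aligned with the delocalised chair cation, so C3 is set cis to both neighbours (4R in ring numbering, which is the 3S centre of 13). The step needs all-cis diastereoselectivity and chemoselectivity against 2-oxonia-Cope scrambling, benzylic ionisation and Friedel–Crafts attack by ring B. The aliphatic carbinol of 6 and the weakly donating para-acetoxy group of 7 hold back the first two, and the fast six-membered chair closure together with the excess of trifluoroacetate at 0 °C should outrun the seven-membered or intermolecular arene attack.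

Step 5
Reactants: 10 (2S,4R,6S)-2-(4-acetoxy-3-methoxyphenyl)-6-{2-[4-(benzyloxy)-3,5-dimethoxyphenyl]ethyl}oxan-4-yl trifluoroacetate
Product: 11 (2S,4R,6S)-6-{2-[4-(benzyloxy)-3,5-dimethoxyphenyl]ethyl}-2-(4-hydroxy-3-methoxyphenyl)oxan-4-ol
Conditions: K2CO3 (0.5 equiv), MeOH, 0 °C to rt; NH4Cl aq work-up
Reagents that add atoms: none
Why: Base-catalysed transesterification (methanolysis): the trifluoroacetate and the aryl acetate are both activated esters and should fall at room temperature, while the benzyl ether, the ring ether and all three stereocentres are untouched.

Step 6
Reactants: 11 (2S,4R,6S)-6-{2-[4-(benzyloxy)-3,5-dimethoxyphenyl]ethyl}-2-(4-hydroxy-3-methoxyphenyl)oxan-4-ol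
Product: 13 (3S,5S)-1-(4-hydroxy-3-methoxyphenyl)-7-(4-hydroxy-3,5-dimethoxyphenyl)heptane-3,5-diol (CNP0317264.1), via debenzylated tetrahydropyranol 12 (not isolated)
Conditions: H2 (3 bar), Pd/C (10 wt% Pd), EtOH, HCl (0.1 equiv), rt
Reagents that add atoms: none
Why: Catalytic hydrogenolysis of benzylic C–O bonds: the benzyl ether goes first (12), then the ring C1–O bond, a benzylic ether activated by the para-hydroxyl of ring A and by the trace of acid, as in the hydrogenolytic opening of guaiacyl-substituted cyclic benzylic ethers of lignans. C1 becomes a methylene group, and the non-benzylic C3–O and C5–O bonds keep their configuration.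

## Compound list

1 | 4-allyl-2,6-dimethoxyphenol | C=CCc1cc(OC)c(O)c(OC)c1 | starting material
2 | 2-(benzyloxy)-1,3-dimethoxy-5-(prop-2-en-1-yl)benzene | C=CCc1cc(OC)c(OCc2ccccc2)c(OC)c1 | intermediate
3 | 3-[4-(benzyloxy)-3,5-dimethoxyphenyl]propan-1-ol | OCCCc1cc(OC)c(OCc2ccccc2)c(OC)c1 | intermediate
4 | allyl acetate | C=CCOC(C)=O | starting material
5 | 3-[4-(benzyloxy)-3,5-dimethoxyphenyl]propanal | O=CCCc1cc(OC)c(OCc2ccccc2)c(OC)c1 | intermediate (not isolated)
6 | (3S)-1-[4-(benzyloxy)-3,5-dimethoxyphenyl]hex-5-en-3-ol | C=CC[C@@H](O)CCc1cc(OC)c(OCc2ccccc2)c(OC)c1 | intermediate
7 | vanillin acetate (4-formyl-2-methoxyphenyl acetate) | CC(=O)Oc1ccc(C=O)cc1OC | starting material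
8 | (E)-oxocarbenium ion from 6 and 7, {(3S)-1-[4-(benzyloxy)-3,5-dimethoxyphenyl]hex-5-en-3-yl}[(4-acetoxy-3-methoxyphenyl)methylidene]oxonium | C=CC[C@@H](/[O+]=C/c1ccc(OC(C)=O)c(OC)c1)CCc1cc(OC)c(OCc2ccccc2)c(OC)c1 | intermediate (not isolated)
9 | 2,6-cis-2-(4-acetoxy-3-methoxyphenyl)-6-{2-[4-(benzyloxy)-3,5-dimethoxyphenyl]ethyl}oxan-4-ylium | O1[C@H](c2ccc(OC(C)=O)c(OC)c2)C[CH+]C[C@@H]1CCc1cc(OC)c(OCc2ccccc2)c(OC)c1 | intermediate (not isolated)
10 | (2S,4R,6S)-2-(4-acetoxy-3-methoxyphenyl)-6-{2-[4-(benzyloxy)-3,5-dimethoxyphenyl]ethyl}oxan-4-yl trifluoroacetate (all-cis) | O1[C@H](c2ccc(OC(C)=O)c(OC)c2)C[C@H](OC(=O)C(F)(F)F)C[C@@H]1CCc1cc(OC)c(OCc2ccccc2)c(OC)c1 | intermediate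
11 | (2S,4R,6S)-6-{2-[4-(benzyloxy)-3,5-dimethoxyphenyl]ethyl}-2-(4-hydroxy-3-methoxyphenyl)oxan-4-ol | O1[C@H](c2ccc(O)c(OC)c2)C[C@H](O)C[C@@H]1CCc1cc(OC)c(OCc2ccccc2)c(OC)c1 | intermediate
12 | (2S,4R,6S)-6-[2-(4-hydroxy-3,5-dimethoxyphenyl)ethyl]-2-(4-hydroxy-3-methoxyphenyl)oxan-4-ol | O1[C@H](c2ccc(O)c(OC)c2)C[C@H](O)C[C@@H]1CCc1cc(OC)c(O)c(OC)c1 | intermediate (not isolated)
13 | (3S,5S)-1-(4-hydroxy-3-methoxyphenyl)-7-(4-hydroxy-3,5-dimethoxyphenyl)heptane-3,5-diol | COc1cc(CC[C@H](O)C[C@@H](O)CCc2cc(OC)c(O)c(OC)c2)ccc1O | target

## Step count and least certain steps

Total step count: 6. Longest linear sequence: 6 steps (1 to 13); 4 and 7 are purchased.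

Step 4 (key step). Several processes may interfere:
- Electrophilic aromatic substitution by ring B. Its positions next to the chain are activated by two methoxy groups and may attack 8 or 9, within the molecule (seven-membered closure) or between molecules.
- Acid-induced loss of the benzyl group.
- 2-Oxonia-Cope exchange, which would scramble the side chains and erode the enantiomeric purity set in step 3.
- Incomplete equatorial selectivity in the capture at C3.

The fallback leaves cation chemistry altogether, sets out from 3 and comes back at 13. Alcohol 3 is oxidised with Dess–Martin periodinane to aldehyde 5, here isolated. Commercial zingerone F1 is benzylated (BnBr, K2CO3, DMF) to 4-[4-(benzyloxy)-3-methoxyphenyl]butan-2-one F2. Its kinetic methyl-side enolate (LiN(i-Pr)2, THF, −78 °C) adds to 5 to give the racemic 5-hydroxyheptan-3-one F3, and Dess–Martin oxidation gives the heptane-3,5-dione F4. Noyori hydrogenation of the 1,3-diketone with RuCl2[(S)-BINAP] (H2, MeOH), a known catalyst-controlled route to anti 1,3-diols, should give the (3S,5S)-diol bis(benzyl ether) F5. Hydrogenolysis (H2, Pd/C, EtOH) of both benzyl ethers then gives 13.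

Step 6. The hydrogenolysis may stop after debenzylation, leaving the ring C1–O bond intact, because a 2-aryltetrahydropyran is a less accessible benzylic ether than an open-chain one; forcing the conditions invites solvolysis at C1 or partial saturation of the arenes. The fallback changes the mechanism from surface hydrogenolysis to ionic hydrogenation, sets out from 11 and comes back at 13. Et3SiH with BF3·OEt2 in CH2Cl2 at −40 to 0 °C should ionise the C1–O bond with the help of the para-hydroxyl and deliver hydride to C1, giving (3S,5S)-7-[4-(benzyloxy)-3,5-dimethoxyphenyl]-1-(4-hydroxy-3-methoxyphenyl)heptane-3,5-diol F6. A neutral hydrogenolysis (H2, Pd/C, EtOH) of the remaining benzyl ether then gives 13.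

Step 3. Conversion may be incomplete, because the redox-neutral cycle depends on a balance between alcohol dehydrogenation and aldehyde allylation, and the facial selectivity may be lower than hoped or opposite in sense to the assumption. The fallback replaces the catalytic redox coupling by a stoichiometric chiral allyl reagent, sets out from 3 and comes back at 6. Parikh–Doering oxidation (SO3·pyridine, DMSO, i-Pr2NEt) gives aldehyde 5, here isolated. Brown allylboration at −78 °C with the antipode of Ipc2B(allyl) that attacks the Re face of 5, followed by oxidative work-up, gives 6. This fallback makes no compound outside the compound list (F0).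

## Further compounds

F1 | step 4 | zingerone, 4-(4-hydroxy-3-methoxyphenyl)butan-2-one | CC(=O)CCc1ccc(O)c(OC)c1
F2 | step 4 | 4-[4-(benzyloxy)-3-methoxyphenyl]butan-2-one | CC(=O)CCc1ccc(OCc2ccccc2)c(OC)c1
F3 | step 4 | rac-7-[4-(benzyloxy)-3,5-dimethoxyphenyl]-1-[4-(benzyloxy)-3-methoxyphenyl]-5-hydroxyheptan-3-one | COc1cc(CCC(=O)CC(O)CCc2cc(OC)c(OCc3ccccc3)c(OC)c2)ccc1OCc1ccccc1
F4 | step 4 | 7-[4-(benzyloxy)-3,5-dimethoxyphenyl]-1-[4-(benzyloxy)-3-methoxyphenyl]heptane-3,5-dione | COc1cc(CCC(=O)CC(=O)CCc2cc(OC)c(OCc3ccccc3)c(OC)c2)ccc1OCc1ccccc1
F5 | step 4 | (3S,5S)-7-[4-(benzyloxy)-3,5-dimethoxyphenyl]-1-[4-(benzyloxy)-3-methoxyphenyl]heptane-3,5-diol | COc1cc(CC[C@H](O)C[C@@H](O)CCc2cc(OC)c(OCc3ccccc3)c(OC)c2)ccc1OCc1ccccc1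
F6 | step 6 | (3S,5S)-7-[4-(benzyloxy)-3,5-dimethoxyphenyl]-1-(4-hydroxy-3-methoxyphenyl)heptane-3,5-diol | COc1cc(CC[C@H](O)C[C@@H](O)CCc2cc(OC)c(OCc3ccccc3)c(OC)c2)ccc1O
F0 | step 3 | none | none
A1 | alternative 1 | propane-1,3-diol | OCCCO
A2 | alternative 1 | (4S,6S)-nona-1,8-diene-4,6-diol | C=CC[C@H](O)C[C@@H](O)CC=C
A3 | alternative 2 | (1R,2E,5E,7R)-1-[3-methoxy-4-(pivaloyloxy)phenyl]-7-[3,5-dimethoxy-4-(pivaloyloxy)phenyl]hepta-2,5-diene-1,7-diyl diacetate | COc1cc([C@H](OC(C)=O)/C=C/C/C=C/[C@@H](OC(C)=O)c2cc(OC)c(OC(=O)C(C)(C)C)c(OC)c2)ccc1OC(=O)C(C)(C)C
A4 | alternative 2 | (1E,3R,5R,6E)-1-[3-methoxy-4-(pivaloyloxy)phenyl]-7-[3,5-dimethoxy-4-(pivaloyloxy)phenyl]hepta-1,6-diene-3,5-diyl diacetate | COc1cc(/C=C/[C@H](OC(C)=O)C[C@@H](OC(C)=O)/C=C/c2cc(OC)c(OC(=O)C(C)(C)C)c(OC)c2)ccc1OC(=O)C(C)(C)C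
A5 | alternative 3 | (2R,4R)-1,2:4,5-diepoxypentane | C1O[C@@H]1C[C@@H]1CO1
A6 | alternative 3 | 2-[4-(benzyloxy)-3-methoxyphenyl]-1,3-dithiane | COc1cc(C2SCCCS2)ccc1OCc1ccccc1
A7 | alternative 3 | 2-[4-(benzyloxy)-3,5-dimethoxyphenyl]-1,3-dithiane | COc1cc(C2SCCCS2)cc(OC)c1OCc1ccccc1
A8 | alternative 3 | (2R,4R)-1-{2-[4-(benzyloxy)-3-methoxyphenyl]-1,3-dithian-2-yl}-5-{2-[4-(benzyloxy)-3,5-dimethoxyphenyl]-1,3-dithian-2-yl}pentane-2,4-diol | COc1cc(C2(C[C@H](O)C[C@@H](O)CC3(c4cc(OC)c(OCc5ccccc5)c(OC)c4)SCCCS3)SCCCS2)ccc1OCc1ccccc1
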